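**Assumption (one line):** (R)-t-BuPyOx is taken as the ligand antipode that gives the 2S flavanone, by analogy with its sense of induction on cyclic enones; this is confirmed by chiral HPLC/CD on the first run and the (S)-ligand is used if the sense is reversed.

## Retrosynthetic overview

1. The C2–C1′ bond and the (2S) centre come from a Pd(II)/PyOx enantioselective conjugate arylation of chromone 15 with boronic acid 19; global MOM removal then gives the target.
2. The C6–C1″ bond comes from a Pd-catalysed, geometry-retentive allyl–aryl coupling of 6-borylchromone 9 with (E)-allylic carbonate 14, whose E-olefin is set by Zr-catalysed carboalumination.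
3. The pyranone ring is the only ring built (A and B rings are resorcinol and catechol); it is closed by a Rh-catalysed aldehyde C–H hydroacylation/annulation of salicylaldehyde 6 with ethoxyacetylene (new).
4. The A-ring pattern comes from resorcinol: bromination between the two ethers (future C6), Ir C–H borylation/oxidation at the meta position (future O1), then ortho-formylation. Symmetry removes any C6/C8 ambiguity.

## Route

### A-ring / chromone branch

**Step 1**
Reactants: 1 resorcinol
Product: 2, 1,3-bis(methoxymethoxy)benzene
Conditions: MOMCl (2.5 equiv), i-Pr2NEt, CH2Cl2, 0 °C → rt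
Reagents that add atoms: chloromethyl methyl ether, COCCl
Why: Standard MOM acetalisation of both phenols; the MOM ethers are base-stable and serve as ortho-directing groups in step 2.

**Step 2**
Reactants: 2 1,3-bis(methoxymethoxy)benzene
Product: 3, 2-bromo-1,3-bis(methoxymethoxy)benzene
Conditions: n-BuLi, THF, 0 °C → rt; then BrCCl2CCl2Br, −78 °C → rt
Reagents that add atoms: 1,2-dibromotetrachloroethane, BrC(Cl)(Cl)C(Cl)(Cl)Br
Why: Directed ortho-metalation; the two OMOM groups cooperatively direct lithiation to C2, and the aryllithium is brominated there.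

**Step 3**
Reactants: 3 2-bromo-1,3-bis(methoxymethoxy)benzene
Product: 4, 2-[4-bromo-3,5-bis(methoxymethoxy)phenyl]-4,4,5,5-tetramethyl-1,3,2-dioxaborolane
Conditions: [Ir(OMe)(cod)]2 (1.5 mol %), dtbpy (3 mol %), B2pin2, THF, 80 °C
Reagents that add atoms: bis(pinacolato)diboron, CC1(C)OB(B2OC(C)(C)C(C)(C)O2)OC1(C)C
Why: Sterically controlled Ir-catalysed aromatic C–H borylation; C5 is the only C–H without an ortho substituent, and the C–Br bond is tolerated.

**Step 4**
Reactants: 4 aryl pinacol boronate
Product: 5, 4-bromo-3,5-bis(methoxymethoxy)phenol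
Conditions: 30% H2O2, aq NaOH, THF, 0 °C
Reagents that add atoms: hydrogen peroxide, OO
Why: Boronate oxidation (1,2-aryl shift in the peroxoborate) gives the phenol that becomes the ring oxygen O1; ArBr and MOM groups are inert.

**Step 5**
Reactants: 5 4-bromo-3,5-bis(methoxymethoxy)phenol
Product: 6, 3-bromo-6-hydroxy-2,4-bis(methoxymethoxy)benzaldehyde
Conditions: MgCl2, Et3N, (CH2O)n, MeCN, reflux
Reagents that add atoms: paraformaldehyde (formaldehyde), C=O
Why: Magnesium-phenoxide ortho-formylation (Casnati–Skattebøl); the two ortho positions are equivalent and the para position is blocked by Br, so only one salicylaldehyde can form.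

**Step 6**
Reactants: 6 3-bromo-6-hydroxy-2,4-bis(methoxymethoxy)benzaldehyde; 7 ethoxyacetylene (3 equiv)
Product: 8, 6-bromo-5,7-bis(methoxymethoxy)-4H-chromen-4-one
Conditions: [Rh(cod)Cl]2 (2.5 mol %), dppf (5 mol %), Na2CO3 (20 mol %), toluene, 70 °C (sealed); then PPTS (10 mol %), 50 °C
Reagents that add atoms: none (C2 and C3 come from 7; EtOH is lost)
Why: Proposed new method: the phenoxide-bound Rh(I) adds oxidatively into the aldehyde C–H bond to give a five-membered acyl-rhodium hydride, which hydrometalates the polarised ynol ether (H to the O-bearing carbon, Rh to the terminal carbon) and reductively eliminates to the (E)-β-ethoxyvinyl 2-hydroxyaryl ketone; 6-endo oxa-Michael addition and loss of EtOH then give the chromone in one redox-neutral operation. The closest known reactions are the Rh/dppf-catalysed chelation-assisted hydroacylation of ordinary alkynes by salicylaldehydes and tandem hydroacylation/oxa-Michael chromanone syntheses; an alkynyl ether as a traceless two-carbon unit has not, to my knowledge, been shown.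

**Step 7**
Reactants: 8 6-bromo-5,7-bis(methoxymethoxy)-4H-chromen-4-one
Product: 9, 5,7-bis(methoxymethoxy)-6-(4,4,5,5-tetramethyl-1,3,2-dioxaborolan-2-yl)-4H-chromen-4-one
Conditions: Pd2(dba)3 (2 mol %), XPhos (8 mol %), B2pin2, KOAc, dioxane, 90 °C
Reagents that add atoms: bis(pinacolato)diboron, CC1(C)OB(B2OC(C)(C)C(C)(C)O2)OC1(C)C
Why: Miyaura borylation with a bulky biarylphosphine suited to the di-ortho-alkoxy bromide; it turns the arene into the nucleophile so that the allyl partner can enter as a geometry-defined electrophile.

### Side-chain branch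

**Step 8**
Reactants: 10 hex-5-ynoic acid
Product: 11, methyl hex-5-ynoate
Conditions: MeOH, H2SO4 (cat.), reflux
Reagents that add atoms: methanol, CO
Why: Fischer esterification.

**Step 9**
Reactants: 11 methyl hex-5-ynoate
Product: 12, 2-methylhept-6-yn-2-ol
Conditions: MeMgBr (3.5 equiv), THF, 0 °C → rt; aq NH4Cl
Reagents that add atoms: methylmagnesium bromide, C[Mg]Br
Why: Double Grignard addition to the ester gives the tertiary alcohol; the alkynyl C–H only consumes one equivalent reversibly.

**Step 10**
Reactants: 12 2-methylhept-6-yn-2-ol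
Product: 13, (2E)-3,7-dimethyloct-2-ene-1,7-diol
Conditions: Me3Al (3.5 equiv), Cp2ZrCl2 (0.25 equiv), CH2Cl2, 0 °C → rt; then n-BuLi, THF, −78 °C; (CH2O)n, −78 °C → rt
Reagents that add atoms: trimethylaluminium, C[Al](C)C; paraformaldehyde, C=O
Why: Negishi Zr-catalysed carboalumination adds Me and Al syn across the alkyne (Me internal, >98% E), and the alkenylalanate is trapped with formaldehyde, so the E-trisubstituted olefin is fixed here.

**Step 11**
Reactants: 13 (2E)-3,7-dimethyloct-2-ene-1,7-diol
Product: 14, (2E)-7-hydroxy-3,7-dimethyloct-2-en-1-yl methyl carbonate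
Conditions: ClCO2Me (1.2 equiv), pyridine, CH2Cl2, 0 °C
Reagents that add atoms: methyl chloroformate, COC(=O)Cl
Why: Chemoselective acylation of the primary allylic OH; the tertiary OH does not react under these conditions.

### Fragment union

**Step 12**
Reactants: 9 6-borylchromone; 14 allylic methyl carbonate
Product: 15, 6-[(2E)-7-hydroxy-3,7-dimethyloct-2-en-1-yl]-5,7-bis(methoxymethoxy)-4H-chromen-4-one
Conditions: Pd(PPh3)4 (5 mol %), KF (3 equiv), THF/H2O (10:1), 50 °C
Reagents that add atoms: none
Why: Suzuki–Miyaura-type allyl–aryl coupling: Pd(0) ionises the carbonate to a π-allyl complex whose disubstituted terminus keeps its geometry (isomerisation would need a tertiary σ-allyl), and the aryl group is delivered by reductive elimination at the unhindered CH2 terminus, giving the linear E product.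

### B-ring branch

**Step 13**
Reactants: 16 catechol
Product: 17, 1,2-bis(methoxymethoxy)benzene
Conditions: MOMCl (2.5 equiv), i-Pr2NEt, CH2Cl2, 0 °C → rt
Reagents that add atoms: chloromethyl methyl ether, COCCl
Why: MOM protection of both phenols.

**Step 14**
Reactants: 17 1,2-bis(methoxymethoxy)benzene
Product: 18, 2-[3,4-bis(methoxymethoxy)phenyl]-4,4,5,5-tetramethyl-1,3,2-dioxaborolane
Conditions: [Ir(OMe)(cod)]2 (1.5 mol %), dtbpy (3 mol %), B2pin2, THF, 80 °C
Reagents that add atoms: bis(pinacolato)diboron, CC1(C)OB(B2OC(C)(C)C(C)(C)O2)OC1(C)C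
Why: Ir-catalysed C–H borylation of a 1,2-disubstituted arene occurs only at C4 (the C–H with no ortho substituent), giving the 3,4-dioxygenated aryl boronate directly.

**Step 15**
Reactants: 18 aryl pinacol boronate
Product: 19, [3,4-bis(methoxymethoxy)phenyl]boronic acid
Conditions: NaIO4, NH4OAc, acetone/H2O, rt
Reagents that add atoms: water, O
Why: Oxidative cleavage of the pinacol unit releases the free boronic acid needed for the Pd(II) conjugate addition; the conditions are mild enough for MOM ethers.

### Endgame

**Step 16**
Reactants: 15 6-allylchromone; 19 arylboronic acid (2 equiv)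
Product: 20, (2S)-2-[3,4-bis(methoxymethoxy)phenyl]-6-[(2E)-7-hydroxy-3,7-dimethyloct-2-en-1-yl]-5,7-bis(methoxymethoxy)-2,3-dihydro-4H-chromen-4-one
Conditions: Pd(OCOCF3)2 (7.5 mol %), (R)-t-BuPyOx (9 mol %), NH4PF6 (30 mol %), H2O (5 equiv), ClCH2CH2Cl, 60 °C
Reagents that add atoms: none
Why: Pd(II)/pyridine-oxazoline enantioselective conjugate addition of an arylboronic acid to a chromone; the C2 centre is set by enantioface-selective insertion of C2=C3 into the aryl–Pd(PyOx) bond, and the base-free, mildly acidic medium avoids retro-oxa-Michael racemisation and leaves the isolated trisubstituted alkene and tertiary OH untouched.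

**Step 17**
Reactants: 20 tetra-MOM flavanone
Product: 21, prokinawan
Conditions: TMSOTf (10 equiv), 2,2′-bipyridyl (15 equiv), MeCN, 0 °C → rt; then H2O; then 10% aq citric acid/THF, rt
Reagents that add atoms: none
Why: Bipyridyl-buffered silyl triflate cleavage of aryl MOM ethers (via aryl TMS ethers hydrolysed on work-up) is near-neutral, so the tertiary alcohol (transiently O-TMS), the ortho-allyl phenol and the base-labile C2 centre should survive.

## Compound list

1 | resorcinol | Oc1cccc(O)c1 | starting material
2 | 1,3-bis(methoxymethoxy)benzene | COCOc1cccc(OCOC)c1 | intermediate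
3 | 2-bromo-1,3-bis(methoxymethoxy)benzene | COCOc1cccc(OCOC)c1Br | intermediate
4 | 2-[4-bromo-3,5-bis(methoxymethoxy)phenyl]-4,4,5,5-tetramethyl-1,3,2-dioxaborolane | COCOc1cc(B2OC(C)(C)C(C)(C)O2)cc(OCOC)c1Br | intermediate
5 | 4-bromo-3,5-bis(methoxymethoxy)phenol | COCOc1cc(O)cc(OCOC)c1Br | intermediate
6 | 3-bromo-6-hydroxy-2,4-bis(methoxymethoxy)benzaldehyde | COCOc1cc(O)c(C=O)c(OCOC)c1Br | intermediate
7 | ethoxyacetylene | CCOC#C | starting material
8 | 6-bromo-5,7-bis(methoxymethoxy)-4H-chromen-4-one | COCOc1cc2occc(=O)c2c(OCOC)c1Br | intermediate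
9 | 5,7-bis(methoxymethoxy)-6-(4,4,5,5-tetramethyl-1,3,2-dioxaborolan-2-yl)-4H-chromen-4-one | COCOc1cc2occc(=O)c2c(OCOC)c1B3OC(C)(C)C(C)(C)O3 | intermediate
10 | hex-5-ynoic acid | C#CCCCC(=O)O | starting material
11 | methyl hex-5-ynoate | C#CCCCC(=O)OC | intermediate
12 | 2-methylhept-6-yn-2-ol | C#CCCCC(C)(C)O | intermediate
13 | (2E)-3,7-dimethyloct-2-ene-1,7-diol | C/C(=C\CO)CCCC(C)(C)O | intermediate
14 | (2E)-7-hydroxy-3,7-dimethyloct-2-en-1-yl methyl carbonate | C/C(=C\COC(=O)OC)CCCC(C)(C)O | intermediate
15 | 6-[(2E)-7-hydroxy-3,7-dimethyloct-2-en-1-yl]-5,7-bis(methoxymethoxy)-4H-chromen-4-one | C/C(=C\Cc1c(OCOC)cc2occc(=O)c2c1OCOC)CCCC(C)(C)O | intermediate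
16 | catechol | Oc1ccccc1O | starting material
17 | 1,2-bis(methoxymethoxy)benzene | COCOc1ccccc1OCOC | intermediate
18 | 2-[3,4-bis(methoxymethoxy)phenyl]-4,4,5,5-tetramethyl-1,3,2-dioxaborolane | COCOc1ccc(B2OC(C)(C)C(C)(C)O2)cc1OCOC | intermediate
19 | [3,4-bis(methoxymethoxy)phenyl]boronic acid | COCOc1ccc(B(O)O)cc1OCOC | intermediate
20 | (2S)-2-[3,4-bis(methoxymethoxy)phenyl]-6-[(2E)-7-hydroxy-3,7-dimethyloct-2-en-1-yl]-5,7-bis(methoxymethoxy)-2,3-dihydro-4H-chromen-4-one | C/C(=C\Cc1c(OCOC)cc2c(c1OCOC)C(=O)C[C@@H](c1ccc(OCOC)c(OCOC)c1)O2)CCCC(C)(C)O | intermediate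
21 | prokinawan, (2S)-2-(3,4-dihydroxyphenyl)-5,7-dihydroxy-6-[(2E)-7-hydroxy-3,7-dimethyloct-2-en-1-yl]-2,3-dihydro-4H-chromen-4-one | C/C(=C\Cc1c(O)cc2c(c1O)C(=O)C[C@@H](c1ccc(O)c(O)c1)O2)CCCC(C)(C)O | target

## Summary

**Total step count:** 17
**Longest linear sequence:** 10 steps (1–7, 12, 16, 17). The side-chain branch contributes 4 steps and the B-ring branch 3 steps before they join.

**Three steps most likely to fail**

- **Step 6 (new Rh hydroacylation/annulation with ethoxyacetylene).** Risks are alkyne oligomerisation, the wrong hydrometalation regiochemistry and a hindered 2,6-disubstituted aldehyde. Fallback (known chemistry): add ethynylmagnesium bromide to aldehyde 6, oxidise the propargylic alcohol with MnO2 to the 2-hydroxyaryl ynone, and close the ring by Et2NH-mediated 6-endo cyclisation via the enaminone to give the same chromone 8.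
- **Step 12 (coupling of the di-ortho-alkoxy aryl boronate with the allylic carbonate).** Risks are slow transmetalation and protodeboronation. Fallback: give up the late union and install the chain at the start. Lithiate 2 at C2 (no bromide), transmetalate to copper (CuBr·SMe2) and alkylate with the allylic bromide made from 13 (tertiary OH as its TES ether), then carry the chain through borylation/oxidation, formylation and chromone formation. This is established chemistry for 2-geranylresorcinol ethers but is less convergent.
- **Step 17 (four-fold MOM removal next to a tertiary alcohol, an ortho-allyl phenol and the C2 centre).** Risks are incomplete cleavage, chroman formation and dehydration. Fallback: change the protecting-group plan before any sensitive group is present. Cleave the MOM ethers of bromochromone 8 with HCl/MeOH, re-protect as TBS ethers, prepare the B-ring boronic acid from 1,2-bis(TBSO)benzene, and finish with Et3N·3HF desilylation.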